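Early in the larch run, at 3.00 min, single-handed Z has turned the racemate of D and E, with reagent J, into Q at 13.6% and X at 5.0%, a ratio of 2.72.

all flasks: D 0.57 M; E 0.57 M; J 1.71 M
- oak: Z 85 mM; run made earlier
- larch: Z 310 mM; run made earlier
- summer: Z 100 mM; time 80 min
- dawn: Z 400 mM; time 80 min

| run | time / min | Q / % | X / % |
|---|---|---|---|
| oak | 4.00 | 5.9 | 3.3 |
| oak | 10.0 | 11.7 | 4.1 |
| oak | 20.0 | 17.2 | 6.5 |
| oak | 30.0 | 20.9 | 8.2 |
| oak | 40.0 | 21.6 | 7.9 |
| larch | 3.00 | 13.6 | 5.0 |
| larch | 6.00 | 24.0 | 8.2 |
| larch | 12.0 | 33.9 | 12.8 |
| larch | 20.0 | 40.3 | 15.6 |
| larch | 40.0 | 45.3 | 17.5 |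

(readings scatter by 0.5 percentage points)

- Z is single-handed; D and E are mirror images of each other, charged as a racemate, each of them at the stated concentration
- an excess is the difference of the two amounts in percent of their sum
- an excess is below zero if the other one leads

1. which one finishes higher in excess of Q over X in the product ("neither" within 2 percentage points) (summer / dawn / neither)
2. excess of Q over X in the product at the end, summer
3. excess of Q over X in the product at the end, dawn

I test that ratio against two extreme flasks. In the first, D and E do not interconvert, so Q cannot pass a fraction 0.5 of the pool and the ratio falls as D thins out: with Q at 45.3%, the early ratio puts X at 29.0%. In the second, the step between D and E is so quick that I treat it as finished at each moment. D and E then stay equal, like a copolymer feed held constant, and the product shows no composition drift.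

Larch at 40.0 min reads X at 17.5%, below that first figure. Oak at 40.0 min, with less Z, reads a ratio of 2.73. Within the scatter, I read oak and larch as lying close to the second extreme, a dynamic kinetic resolution.

So I carry the capture ratio, Q formed per X formed (the selectivity factor), read from the last larch reading as 2.59. Its excess is the ratio less one over the ratio plus one, 44.3%. In the second extreme Z and time cancel from this ratio, so I expect that figure for summer and for dawn, though dawn's 400 mM of Z lies beyond larch's 310 mM.

The forecast gives 45% for summer and 45% for dawn, slightly above mine, and for the higher one neither, on the ground that “D and E must interconvert quickly relative to reaction”.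

The flasks give 44.3% for summer and 43.9% for dawn, so the higher one is neither.

    J + Z + D → Z + Q (k = 0.00390 L² mol⁻² s⁻¹)
    J + Z + E → Z + X (k = 0.00150 L² mol⁻² s⁻¹)
    D ⇌ E (k = 0.0340 s⁻¹)
    J → G (k = 7.40 × 10⁻⁴ s⁻¹)

At the end of dawn, D and E stand level at 13.9% and 13.9%, while Q has reached 52.0%. Dividing that Q by the capture ratio of 2.59 gives 20.1%, and X stands at 20.3%. In a flask like summer charged with 1.0 M of J, Q ends at 16.8%, the same division gives 6.49%, and X stands at 6.47%.

(Readings and results were generated by integration with made-up constants; scatter was added.)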